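**Retrosynthetic overview**
1. Target 13 ⇒ C1'–O bond: enantioselective formal hydration (copper-catalysed dearomative protoboration, then B→O oxidation) of the free triol 11, as the last step so that the arene hydrate never meets a deprotection.
2. 11 ⇒ biaryl triflate 9 by O-demethylation and C1'–OTf hydrogenolysis.
3. 9 ⇒ 7,7'-Suzuki union of bromonaphthol 6 (as its boronate 8) with its own triflate 7; both halves come from one naphthalene.
4. 6 ⇒ toluate-anion Michael/Dieckmann benzannulation of bromo-toluate 3 with enone 4; 3 from ethyl 6-methylsalicylate 1.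
5. Ring order: benzoate ring (given) → acetyl-bearing ring of each naphthalene → biaryl bond → dearomatisation of one acetyl-bearing ring last.

Assumption: the biaryl axis has only two ortho substituents (8-OH, 8'-OH) and rotates freely, so only C1' and C2' are controlled; primed locants are those of the dihydronaphthalene half.

**Step 1**
Reactants: 1 ethyl 2-hydroxy-6-methylbenzoate
Product: 2 ethyl 3-bromo-2-hydroxy-6-methylbenzoate
Conditions: NBS (1.0 equiv), i-Pr2NH (10 mol %), CH2Cl2, 0 °C → rt
Reagents that add atoms: N-bromosuccinimide, O=C1CCC(=O)N1Br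
Why: Amine-mediated ortho-bromination of a phenol (electrophilic aromatic substitution), in which the N-bromoamine hydrogen-bonded to the phenol delivers bromine to the only free ortho carbon (C3) and not to the para carbon; no stereocentre.

**Step 2**
Reactants: 2 ethyl 3-bromo-2-hydroxy-6-methylbenzoate
Product: 3 ethyl 3-bromo-2-methoxy-6-methylbenzoate
Conditions: MeI (1.5 equiv), K2CO3 (2 equiv), DMF, 50 °C
Reagents that add atoms: iodomethane, CI
Why: Williamson O-methylation; the methyl ether masks the phenol for the anionic annulation and later marks the 8-oxygen.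

**Step 3**
Reactants: 3 ethyl 3-bromo-2-methoxy-6-methylbenzoate; 4 (E)-4-methoxypent-3-en-2-one
Product: 6 1-(7-bromo-1-hydroxy-8-methoxy-3-methylnaphthalen-2-yl)ethan-1-one, via lithiated toluate 5 (not isolated)
Conditions: LiN(i-Pr)2 (2.4 equiv), THF, −78 °C, 30 min; then 4 (1.2 equiv), −78 °C → rt; aq NH4Cl, then 1 M HCl
Reagents that add atoms: none
Why: Staunton–Weinreb toluate-anion annulation, in which the benzylic anion adds to the β-carbon of the vinylogous ester (Michael), the enolate closes onto the ethyl ester (Dieckmann) and loss of methanol aromatises the ring to the 2-acetyl-3-methyl-1-naphthol; the aryl bromide survives LiN(i-Pr)2 at −78 °C.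

**Step 4**
Reactants: 6 1-(7-bromo-1-hydroxy-8-methoxy-3-methylnaphthalen-2-yl)ethan-1-one
Product: 7 2-acetyl-7-bromo-8-methoxy-3-methylnaphthalen-1-yl trifluoromethanesulfonate
Conditions: Tf2O (1.3 equiv), pyridine (4 equiv), CH2Cl2, 0 °C → rt
Reagents that add atoms: trifluoromethanesulfonic anhydride, O=S(=O)(OS(=O)(=O)C(F)(F)F)C(F)(F)F
Why: O-Sulfonylation of the chelated 1-naphthol, which marks the half that will lose its C1 oxygen.

**Step 5**
Reactants: 6 1-(7-bromo-1-hydroxy-8-methoxy-3-methylnaphthalen-2-yl)ethan-1-one (1.1 equiv); 7 2-acetyl-7-bromo-8-methoxy-3-methylnaphthalen-1-yl trifluoromethanesulfonate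
Product: 9 2-acetyl-7-(7-acetyl-8-hydroxy-1-methoxy-6-methylnaphthalen-2-yl)-8-methoxy-3-methylnaphthalen-1-yl trifluoromethanesulfonate, via pinacol boronate 8 (not isolated)
Conditions: 6, B2pin2 (1.15 equiv), PdCl2[Fe(C5H4PPh2)2] (5 mol %), KOAc (3 equiv), 1,4-dioxane, 90 °C; then 7 (1.0 equiv), Pd(PPh3)4 (5 mol %), K3PO4 (3 equiv), H2O (10 vol %), 80 °C
Reagents that add atoms: none
Why: Miyaura borylation followed in the same pot by Suzuki–Miyaura coupling; zerovalent palladium with PPh3 inserts into the C–Br bond of 7 much faster than into its di-ortho-substituted C–OTf bond, so the 7,7'-biaryl forms with the triflate intact.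

**Step 6**
Reactants: 9 2-acetyl-7-(7-acetyl-8-hydroxy-1-methoxy-6-methylnaphthalen-2-yl)-8-methoxy-3-methylnaphthalen-1-yl trifluoromethanesulfonate
Product: 10 1-[7-(7-acetyl-1-methoxy-6-methylnaphthalen-2-yl)-1-hydroxy-8-methoxy-3-methylnaphthalen-2-yl]ethan-1-one
Conditions: Pd(OAc)2 (10 mol %), Fe(C5H4PPh2)2 (12 mol %), HCO2H (3 equiv), Et3N (5 equiv), DMF, 80 °C
Reagents that add atoms: none
Why: Palladium-catalysed formate hydrogenolysis of the aryl triflate (hydride from decarboxylation of a palladium formate) gives the 1'-unsubstituted 2-acetylnaphthalene needed for the hydration.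

**Step 7**
Reactants: 10 1-[7-(7-acetyl-1-methoxy-6-methylnaphthalen-2-yl)-1-hydroxy-8-methoxy-3-methylnaphthalen-2-yl]ethan-1-one
Product: 11 1-[7-(7-acetyl-1-hydroxy-6-methylnaphthalen-2-yl)-1,8-dihydroxy-3-methylnaphthalen-2-yl]ethan-1-one
Conditions: BBr3 (6 equiv), CH2Cl2, −78 → 0 °C; MeOH, then H2O
Reagents that add atoms: none
Why: Lewis-acid cleavage of both aryl methyl ethers, done before the acid- and base-sensitive arene hydrate exists so that the final step needs no deprotection.

**Step 8**
Reactants: 11 1-[7-(7-acetyl-1-hydroxy-6-methylnaphthalen-2-yl)-1,8-dihydroxy-3-methylnaphthalen-2-yl]ethan-1-one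
Product: 13 1-[(1S,2R)-7-(7-acetyl-1,8-dihydroxy-6-methylnaphthalen-2-yl)-1,8-dihydroxy-3-methyl-1,2-dihydronaphthalen-2-yl]ethan-1-one, via benzylic pinacol boronate 12 (not isolated)
Conditions: CuCl (10 mol %), (R,R)-QuinoxP* (11 mol %), NaOt-Bu (20 mol %), B2pin2 (3 equiv), MeOH (4 equiv), THF, N2, 30 °C, 24 h; then NaBO3·4H2O (6 equiv), THF/pH 7 phosphate buffer, 0 °C, 1 h; neutral work-up, reversed-phase purification
Reagents that add atoms: sodium perborate tetrahydrate, [Na+].[O-]B1OO1
Why: Proposed new method: a chiral bisphosphine-ligated copper boryl (monovalent copper, from CuOt-Bu and B2pin2) should add across the C1'=C2' bond of the 2-acetylnaphthalene half, the enone-like bond of highest double-bond character, placing boron on C1' and giving an O-bound copper dienolate in which only the acetyl-bearing ring is dearomatised (the roughly 25 kcal/mol resonance cost is outweighed by trading a B–B bond for C–B and O–B bonds); the ligand fixes the face of attack and hence C1', methanolysis and alkoxide-mediated equilibration at the acidic C2'–H give the trans isomer (Bpin pseudo-axial away from the peri 8'-oxygen, acetyl pseudo-axial to avoid A(1,2) strain with the 3'-methyl), and perborate replaces boron by oxygen with retention to give the (1'S,2'R) arene hydrate; the other half is inert because its C1 carries a chelated donor oxygen, the phenols are tolerated as in protic copper–boron conjugate additions (reversibly capped as ArO–Bpin, freed on work-up), and the pH 7 oxidation avoids re-aromatisation; the closest known reaction types are copper-catalysed enantioselective β-borylation/oxidation of β-aryl enones and copper-catalysed enantioselective dearomative protoboration of indole carboxylates, neither shown on a carbocyclic naphthyl ketone; the ligand enantiomer that gives 1'S is fixed in the first run (mirror-image ligand otherwise).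

**Compound list**
1 | ethyl 2-hydroxy-6-methylbenzoate | CCOC(=O)c1c(C)cccc1O | starting material
2 | ethyl 3-bromo-2-hydroxy-6-methylbenzoate | CCOC(=O)c1c(C)ccc(Br)c1O | intermediate
3 | ethyl 3-bromo-2-methoxy-6-methylbenzoate | CCOC(=O)c1c(C)ccc(Br)c1OC | intermediate
4 | (E)-4-methoxypent-3-en-2-one | CO/C(C)=C/C(C)=O | starting material
5 | ethyl 3-bromo-6-(lithiomethyl)-2-methoxybenzoate (not isolated) | [Li]Cc1ccc(Br)c(OC)c1C(=O)OCC | intermediate
6 | 1-(7-bromo-1-hydroxy-8-methoxy-3-methylnaphthalen-2-yl)ethan-1-one | CC(=O)c1c(C)cc2ccc(Br)c(OC)c2c1O | intermediate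
7 | 2-acetyl-7-bromo-8-methoxy-3-methylnaphthalen-1-yl trifluoromethanesulfonate | CC(=O)c1c(C)cc2ccc(Br)c(OC)c2c1OS(=O)(=O)C(F)(F)F | intermediate
8 | 1-[1-hydroxy-8-methoxy-3-methyl-7-(4,4,5,5-tetramethyl-1,3,2-dioxaborolan-2-yl)naphthalen-2-yl]ethan-1-one (not isolated) | CC(=O)c1c(C)cc2ccc(B3OC(C)(C)C(C)(C)O3)c(OC)c2c1O | intermediate
9 | 2-acetyl-7-(7-acetyl-8-hydroxy-1-methoxy-6-methylnaphthalen-2-yl)-8-methoxy-3-methylnaphthalen-1-yl trifluoromethanesulfonate | CC(=O)c1c(C)cc2ccc(-c3ccc4cc(C)c(C(C)=O)c(OS(=O)(=O)C(F)(F)F)c4c3OC)c(OC)c2c1O | intermediate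
10 | 1-[7-(7-acetyl-1-methoxy-6-methylnaphthalen-2-yl)-1-hydroxy-8-methoxy-3-methylnaphthalen-2-yl]ethan-1-one | CC(=O)c1c(C)cc2ccc(-c3ccc4cc(C)c(C(C)=O)cc4c3OC)c(OC)c2c1O | intermediate
11 | 1-[7-(7-acetyl-1-hydroxy-6-methylnaphthalen-2-yl)-1,8-dihydroxy-3-methylnaphthalen-2-yl]ethan-1-one | CC(=O)c1c(C)cc2ccc(-c3ccc4cc(C)c(C(C)=O)cc4c3O)c(O)c2c1O | intermediate
12 | 1-[(1S,2S)-7-(7-acetyl-1,8-dihydroxy-6-methylnaphthalen-2-yl)-8-hydroxy-3-methyl-1-(4,4,5,5-tetramethyl-1,3,2-dioxaborolan-2-yl)-1,2-dihydronaphthalen-2-yl]ethan-1-one (not isolated) | CC(=O)c1c(C)cc2ccc(-c3ccc4c(c3O)[C@@H](B5OC(C)(C)C(C)(C)O5)[C@H](C(C)=O)C(C)=C4)c(O)c2c1O | intermediate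
13 | 1-[(1S,2R)-7-(7-acetyl-1,8-dihydroxy-6-methylnaphthalen-2-yl)-1,8-dihydroxy-3-methyl-1,2-dihydronaphthalen-2-yl]ethan-1-one | CC(=O)c1c(C)cc2ccc(-c3ccc4c(c3O)[C@@H](O)[C@H](C(C)=O)C(C)=C4)c(O)c2c1O | target

**Totals**
Total steps: 8. Longest linear sequence: 8 (steps 1 → 8; compound 6 enters step 5 both directly and through 7).

**Steps most likely to fail**

Step 8 (the proposed new step; risks are low reactivity at the peri-hindered C1', competing 1,2-borylation of a ketone, and copper binding by the chelating phenols).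

Step 1 (risk: bromination para to the hydrogen-bonded phenol instead of ortho). The fallback sets out from 1 and comes back at 2. The position next to oxygen is addressed through boron instead of by electrophilic substitution: phenol-directed iridium-catalysed ortho C–H borylation (HBpin, then B2pin2, [Ir(OMe)(C8H12)]2, 4,4'-di-tert-butyl-2,2'-bipyridine, cyclohexane, 80 °C; MeOH work-up) gives ethyl 2-hydroxy-6-methyl-3-(4,4,5,5-tetramethyl-1,3,2-dioxaborolan-2-yl)benzoate F1, and copper-mediated bromodeboronation (CuBr2, MeOH/H2O, 80 °C) converts F1 into 2.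

Step 5 (risk: insertion into or hydrolysis of the C–OTf bond, and scrambling in the one-pot borylation/coupling). The fallback sets out from 6 and comes back at 10. The oxygen is removed before the biaryl bond is made, so no triflate is present in the cross-coupling. Bromide 6 is borylated as before and boronate 8 is isolated. Triflation (Tf2O, pyridine) gives 2-acetyl-8-methoxy-3-methyl-7-(4,4,5,5-tetramethyl-1,3,2-dioxaborolan-2-yl)naphthalen-1-yl trifluoromethanesulfonate F2. Formate hydrogenolysis (Pd(OAc)2, Fe(C5H4PPh2)2, HCO2H, Et3N, DMF, 60 °C) gives 1-[8-methoxy-3-methyl-7-(4,4,5,5-tetramethyl-1,3,2-dioxaborolan-2-yl)naphthalen-2-yl]ethan-1-one F3. Suzuki coupling of F3 with bromide 6 (Pd(PPh3)4, K3PO4, dioxane/H2O, 80 °C) gives 10 directly.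

**Further compounds**
F1 | step 1 | ethyl 2-hydroxy-6-methyl-3-(4,4,5,5-tetramethyl-1,3,2-dioxaborolan-2-yl)benzoate | CCOC(=O)c1c(C)ccc(B2OC(C)(C)C(C)(C)O2)c1O
F2 | step 5 | 2-acetyl-8-methoxy-3-methyl-7-(4,4,5,5-tetramethyl-1,3,2-dioxaborolan-2-yl)naphthalen-1-yl trifluoromethanesulfonate | CC(=O)c1c(C)cc2ccc(B3OC(C)(C)C(C)(C)O3)c(OC)c2c1OS(=O)(=O)C(F)(F)F
F3 | step 5 | 1-[8-methoxy-3-methyl-7-(4,4,5,5-tetramethyl-1,3,2-dioxaborolan-2-yl)naphthalen-2-yl]ethan-1-one | CC(=O)c1c(C)cc2ccc(B3OC(C)(C)C(C)(C)O3)c(OC)c2c1
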